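**Retrosynthetic overview**

- Target 23 is 2-(all-E-hexaprenyl)-6-methoxy-3-methyl-1,4-benzoquinone. Ring A is its only ring and is carried through from an aromatic precursor, so no ring is formed in the route.
- The strategy rests on this feature: in ring A the methyl-bearing C3 and the chain-bearing C2 are neighbours, and they are the β- and α-carbons of the C1 carbonyl once C4 is held as a dimethyl ketal. The C5=C6 edge is then a methoxy enol ether whose β-carbon C5 is electron-rich.
- Key disconnections: C3–CH3 by cuprate conjugate addition and C2–C1' by SN2 alkylation of the resulting enolate with all-E-hexaprenyl bromide 16, both in one flask on quinone monoketal 4. Ketal hydrolysis with aromatisation and a mild oxidation then give the quinone.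
- Monoketal 4 comes from 2,4-dimethoxybenzaldehyde by Baeyer–Villiger (Dakin-type) oxidation and PhI(OAc)2/MeOH. Bromide 16 comes from two molecules of (2E,6E)-farnesol joined C12 to C13 by allylic sulfone alkylation and Pd-catalysed desulfonylation.

Key step: step 12

Remark: the target has no stereocentre, only five E alkenes. The stereocentres in 13, 19, 20 and 21 are therefore racemic and transient, and commercial farnesol is taken as the pure (2E,6E) isomer.

**Route**

Step 1
Reactants: 1 2,4-dimethoxybenzaldehyde
Product: 3 2,4-dimethoxyphenol, via 2,4-dimethoxyphenyl formate 2 (not isolated)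
Conditions: mCPBA, CH2Cl2, 0 °C to rt; aq. NaHCO3 wash; then K2CO3 (cat.), MeOH, rt
Reagents that add atoms: mCPBA (3-chloroperoxybenzoic acid), O=C(OO)c1cccc(Cl)c1
Why: Baeyer–Villiger (Dakin-type) oxidation in which the electron-rich 2,4-dimethoxyphenyl group migrates in preference to hydrogen, after which the aryl formate is transesterified by methanol to the free phenol.

Step 2
Reactants: 3 2,4-dimethoxyphenol
Product: 4 2,4,4-trimethoxycyclohexa-2,5-dien-1-one
Conditions: PhI(OAc)2 (1.1 equiv), MeOH, 0 °C; NaHCO3 work-up; used promptly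
Reagents that add atoms: methanol, CO
Why: Oxidative dearomatisation of a 4-alkoxyphenol by a trivalent iodine reagent, in which methanol is captured at the methoxy-bearing para carbon to give the cross-conjugated para-quinone monoketal, the usual outcome for 4-alkoxyphenols.

Step 3
Reactants: 5 (2E,6E)-farnesol
Product: 6 (2E,6E)-farnesyl tert-butyldimethylsilyl ether
Conditions: TBSCl, imidazole, DMF, rt
Reagents that add atoms: tert-butyldimethylsilyl chloride, CC(C)(C)[Si](C)(C)Cl
Why: Imidazole-promoted silylation of a primary allylic alcohol, giving an ether that should survive the allylic oxidation, the sulfone carbanion and the hydride reagent of later steps.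

Step 4
Reactants: 6 (2E,6E)-farnesyl tert-butyldimethylsilyl ether
Product: 7 (2E,6E,10E)-12-(tert-butyldimethylsilyloxy)-2,6,10-trimethyldodeca-2,6,10-trien-1-ol
Conditions: SeO2 (cat.), t-BuOOH, salicylic acid (cat.), CH2Cl2, 0 °C to rt, stopped at partial conversion
Reagents that add atoms: tert-butyl hydroperoxide, CC(C)(C)OO
Why: Riley-type allylic oxidation made catalytic in SeO2 by t-BuOOH (ene reaction then [2,3]-sigmatropic shift) should attack the terminal isopropylidene group, the least hindered alkene and the one farthest from the deactivating allylic oxygen, and oxidise the methyl trans to the chain so that the new alkene is E.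

Step 5
Reactants: 7 (2E,6E,10E)-12-(tert-butyldimethylsilyloxy)-2,6,10-trimethyldodeca-2,6,10-trien-1-ol
Product: 9 (2E,6E,10E)-12-bromo-1-(tert-butyldimethylsilyloxy)-3,7,11-trimethyldodeca-2,6,10-triene, via allylic methanesulfonate 8 (not isolated)
Conditions: MsCl, Et3N, CH2Cl2, −40 °C; then LiBr, THF, −40 to 0 °C
Reagents that add atoms: lithium bromide, [Li+].[Br-]
Why: Mesylation followed by SN2 displacement with bromide at the primary allylic carbon gives the bromide without allylic transposition and without free acid that would cleave the silyl ether.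

Step 6
Reactants: 5 (2E,6E)-farnesol
Product: 10 (2E,6E)-farnesyl bromide
Conditions: PBr3 (0.4 equiv), pyridine (cat.), Et2O, 0 °C; used crude
Reagents that add atoms: phosphorus tribromide, BrP(Br)Br
Why: Bromide displaces the phosphite ester at the primary allylic carbon by SN2 at 0 °C, which keeps the 2E geometry.

Step 7
Reactants: 10 (2E,6E)-farnesyl bromide
Product: 11 (2E,6E)-farnesyl p-tolyl sulfone
Conditions: sodium p-toluenesulfinate (p-TolSO2Na), DMF, rt
Reagents that add atoms: sodium p-toluenesulfinate, [Na+].[O-]S(=O)c1ccc(C)cc1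
Why: S-alkylation of the ambident sulfinate anion by SN2 at the primary allylic bromide gives the crystallisable allylic sulfone.

Step 8
Reactants: 11 (2E,6E)-farnesyl p-tolyl sulfone; 9 (2E,6E,10E)-12-bromo-1-(tert-butyldimethylsilyloxy)-3,7,11-trimethyldodeca-2,6,10-triene
Product: 13 racemic (2E,6E,10E,14E,18E)-1-(tert-butyldimethylsilyloxy)-3,7,11,15,19,23-hexamethyl-13-(p-tolylsulfonyl)tetracosa-2,6,10,14,18,22-hexaene, via α-lithio farnesyl p-tolyl sulfone 12 (not isolated)
Conditions: n-BuLi (1.05 equiv), THF, −78 °C; then 9, −78 to −20 °C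
Reagents that add atoms: none
Why: Julia-type allylic sulfone alkylation, in which the sulfonyl-stabilised allylic carbanion reacts at its α-carbon with the primary allylic bromide by SN2 to form the C12–C13 bond of the C30 chain without touching any alkene; the racemic sulfone stereocentre at C13 is removed in step 9.

Step 9
Reactants: 13 racemic C30 allylic sulfone
Product: 14 (2E,6E,10E,14E,18E)-hexaprenyl tert-butyldimethylsilyl ether
Conditions: PdCl2(dppp) (5 mol %), LiBHEt3 (2.5 equiv), THF, 0 °C
Reagents that add atoms: none
Why: Palladium-catalysed reductive desulfonylation, in which zerovalent palladium formed in the flask ionises the allylic sulfone to a π-allyl complex and hydride is delivered to the less substituted terminus C13, so the C14=C15 alkene should stay in place and E.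

Step 10
Reactants: 14 all-E-hexaprenyl tert-butyldimethylsilyl ether
Product: 15 (2E,6E,10E,14E,18E)-hexaprenol
Conditions: Bu4NF, THF, 0 °C to rt
Reagents that add atoms: none
Why: Fluoride-mediated desilylation driven by the strong Si–F bond, under conditions that leave the skipped polyene untouched.

Step 11
Reactants: 15 all-E-hexaprenol
Product: 16 (2E,6E,10E,14E,18E)-hexaprenyl bromide
Conditions: PBr3 (0.4 equiv), pyridine (cat.), Et2O/hexane, 0 °C, dark; used crude at once
Reagents that add atoms: phosphorus tribromide, BrP(Br)Br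
Why: SN2 bromination of the primary allylic alcohol through its phosphite ester at 0 °C, the standard way to all-E polyprenyl bromides with retention of the 2E alkene.

Step 12
Reactants: 4 2,4,4-trimethoxycyclohexa-2,5-dien-1-one; 17 methyllithium; 16 all-E-hexaprenyl bromide
Product: 20 racemic trans-2,4,4-trimethoxy-5-methyl-6-[(2E,6E,10E,14E,18E)-3,7,11,15,19,23-hexamethyltetracosa-2,6,10,14,18,22-hexaen-1-yl]cyclohex-2-en-1-one, via lithium dimethylcuprate 18 (not isolated), via lithium dienolate 19 (not isolated)
Conditions: CuI (1.4 equiv), 17 (2.8 equiv), Et2O, 0 °C; 4 (1.5 equiv), −78 to −40 °C; then 16 (1.0 equiv), THF/HMPA, −78 to −20 °C; NH4Cl/NH4OH (pH 8) quench; Et3N-deactivated silica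
Reagents that add atoms: methyllithium 17, [Li]C (methyl delivered through lithium dimethylcuprate 18, [Li+].C[Cu-]C)
Why: Cuprate 18, made from CuI and two equivalents of 17, complexes the unsubstituted C2=C3 enone of 4 (target numbering), adds oxidatively to give a trivalent copper β-adduct and reductively eliminates to form C3–CH3 and lithium enolate 19; 19 has no proton on C6, so it cannot equilibrate, and in THF/HMPA it displaces bromide from C1' of 16 by SN2 to form C2–C1'. The closest known reaction type is the tandem cuprate conjugate addition and enolate alkylation of cyclic enones (vicinal difunctionalisation), together with cuprate additions to quinone monoketals. No ring closes. The C3 stereocentre forms as a racemate and the C2 stereocentre is set trans to it by substrate control, the electrophile approaching the half-chair enolate anti to the adjacent methyl; both centres are erased in step 13. The step needs site selectivity between the β-carbons C3 and C5, and the C6 methoxy group secures it by making C5 the electron-rich end of an enol ether on an α-substituted enone; C-alkylation by direct SN2, not O-alkylation or SN2', follows from pairing a soft enolate with a primary allylic bromide. Keeping 4 in slight excess over 18 and 16 as the limiting component should leave no free cuprate to methylate 16 and should suppress a second alkylation at C2.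

Step 13
Reactants: 20 racemic trans ketal ketone
Product: 22 2-(all-E-hexaprenyl)-6-methoxy-3-methylbenzene-1,4-diol, via ene-dione 21 (not isolated)
Conditions: 1 M aq. HCl–THF (1:4), degassed, argon, 0 °C to rt; used crude
Reagents that add atoms: water, O
Why: Acid-catalysed ketal hydrolysis, easy because the C4 oxocarbenium ion is stabilised through the C5=C6 enol ether, gives ene-dione 21, whose C2 and C3 hydrogens are then lost in a double keto–enol tautomerisation that aromatises ring A and removes both stereocentres, while cold dilute aqueous acid favours capture by water over loss of methanol and does not protonate the trisubstituted alkenes.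

Step 14
Reactants: 22 2-(all-E-hexaprenyl)-6-methoxy-3-methylbenzene-1,4-diol
Product: 23 2-(all-E-hexaprenyl)-6-methoxy-3-methyl-1,4-benzoquinone
Conditions: Ag2O, MgSO4, Et2O, rt, dark
Reagents that add atoms: none
Why: Two-electron oxidation of an electron-rich hydroquinone to the para-quinone by Ag2O, a neutral heterogeneous oxidant that should leave the five E alkenes and the terminal isopropylidene group unchanged.

**Compound list**

1 | 2,4-dimethoxybenzaldehyde | COc1ccc(C=O)c(OC)c1 | starting material
2 | 2,4-dimethoxyphenyl formate | COc1ccc(OC=O)c(OC)c1 | intermediate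
3 | 2,4-dimethoxyphenol | COc1ccc(O)c(OC)c1 | intermediate
4 | 2,4,4-trimethoxycyclohexa-2,5-dien-1-one | COC1=CC(OC)(OC)C=CC1=O | intermediate
5 | (2E,6E)-farnesol | OC/C=C(\C)CC/C=C(\C)CCC=C(C)C | starting material
6 | (2E,6E)-farnesyl tert-butyldimethylsilyl ether | CC(C)(C)[Si](C)(C)OC/C=C(\C)CC/C=C(\C)CCC=C(C)C | intermediate
7 | (2E,6E,10E)-12-(tert-butyldimethylsilyloxy)-2,6,10-trimethyldodeca-2,6,10-trien-1-ol | CC(C)(C)[Si](C)(C)OC/C=C(\C)CC/C=C(\C)CC/C=C(\C)CO | intermediate
8 | (2E,6E,10E)-12-(tert-butyldimethylsilyloxy)-2,6,10-trimethyldodeca-2,6,10-trien-1-yl methanesulfonate | CC(C)(C)[Si](C)(C)OC/C=C(\C)CC/C=C(\C)CC/C=C(\C)COS(C)(=O)=O | intermediate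
9 | (2E,6E,10E)-12-bromo-1-(tert-butyldimethylsilyloxy)-3,7,11-trimethyldodeca-2,6,10-triene | CC(C)(C)[Si](C)(C)OC/C=C(\C)CC/C=C(\C)CC/C=C(\C)CBr | intermediate
10 | (2E,6E)-farnesyl bromide | BrC/C=C(\C)CC/C=C(\C)CCC=C(C)C | intermediate
11 | (2E,6E)-farnesyl p-tolyl sulfone | Cc1ccc(cc1)S(=O)(=O)C/C=C(\C)CC/C=C(\C)CCC=C(C)C | intermediate
12 | α-lithio (2E,6E)-farnesyl p-tolyl sulfone | [Li]C(/C=C(\C)CC/C=C(\C)CCC=C(C)C)S(=O)(=O)c1ccc(C)cc1 | intermediate
13 | racemic (2E,6E,10E,14E,18E)-1-(tert-butyldimethylsilyloxy)-3,7,11,15,19,23-hexamethyl-13-(p-tolylsulfonyl)tetracosa-2,6,10,14,18,22-hexaene | CC(C)(C)[Si](C)(C)OC/C=C(\C)CC/C=C(\C)CC/C=C(\C)CC(/C=C(\C)CC/C=C(\C)CCC=C(C)C)S(=O)(=O)c1ccc(C)cc1 | intermediate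
14 | (2E,6E,10E,14E,18E)-hexaprenyl tert-butyldimethylsilyl ether | CC(C)(C)[Si](C)(C)OC/C=C(\C)CC/C=C(\C)CC/C=C(\C)CC/C=C(\C)CC/C=C(\C)CCC=C(C)C | intermediate
15 | (2E,6E,10E,14E,18E)-hexaprenol (3,7,11,15,19,23-hexamethyltetracosa-2,6,10,14,18,22-hexaen-1-ol) | OC/C=C(\C)CC/C=C(\C)CC/C=C(\C)CC/C=C(\C)CC/C=C(\C)CCC=C(C)C | intermediate
16 | (2E,6E,10E,14E,18E)-hexaprenyl bromide | BrC/C=C(\C)CC/C=C(\C)CC/C=C(\C)CC/C=C(\C)CC/C=C(\C)CCC=C(C)C | intermediate
17 | methyllithium | [Li]C | starting material
18 | lithium dimethylcuprate | [Li+].C[Cu-]C | intermediate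
19 | racemic lithium 4,4,6-trimethoxy-3-methylcyclohexa-1,5-dien-1-olate | [Li+].[O-]C1=CC(C)C(OC)(OC)C=C1OC | intermediate
20 | racemic trans-2,4,4-trimethoxy-5-methyl-6-(all-E-hexaprenyl)cyclohex-2-en-1-one (one enantiomer drawn) | COC1=CC(OC)(OC)[C@@H](C)[C@H](C/C=C(\C)CC/C=C(\C)CC/C=C(\C)CC/C=C(\C)CC/C=C(\C)CCC=C(C)C)C1=O | intermediate
21 | racemic trans-2-methoxy-5-methyl-6-(all-E-hexaprenyl)cyclohex-2-ene-1,4-dione (one enantiomer drawn; epimerisable) | COC1=CC(=O)[C@@H](C)[C@H](C/C=C(\C)CC/C=C(\C)CC/C=C(\C)CC/C=C(\C)CC/C=C(\C)CCC=C(C)C)C1=O | intermediate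
22 | 2-(all-E-hexaprenyl)-6-methoxy-3-methylbenzene-1,4-diol | COc1cc(O)c(C)c(C/C=C(\C)CC/C=C(\C)CC/C=C(\C)CC/C=C(\C)CC/C=C(\C)CCC=C(C)C)c1O | intermediate
23 | 2-(all-E-hexaprenyl)-6-methoxy-3-methyl-1,4-benzoquinone | COC1=CC(=O)C(C)=C(C/C=C(\C)CC/C=C(\C)CC/C=C(\C)CC/C=C(\C)CC/C=C(\C)CCC=C(C)C)C1=O | target

**Step count**

Total: 14 steps. Longest linear sequence: 10 steps (steps 3, 4, 5, 8, 9, 10, 11, 12, 13, 14, from farnesol 5 to target 23).

**Steps most likely to fail**

1. Step 12. The cuprate may reduce 4 by single-electron transfer back to phenol 3. The copper-containing enolate aggregate may alkylate slowly, so that residual methylcopper transfers methyl to 16 or proton exchange between 20 and 19 leads to double alkylation at C2. The fallback separates the two bond formations. It sets out from 4: a copper-catalysed conjugate addition with silyl trapping (MeMgBr, CuBr·SMe2 5 mol %, TMSCl, THF, −78 °C, Et3N-buffered work-up) would give racemic trimethyl[(4,4,6-trimethoxy-3-methylcyclohexa-1,5-dien-1-yl)oxy]silane F1, isolated free of copper. MeLi in THF at 0 °C then cleaves the O–Si bond to regenerate lithium enolate 19 without copper, and alkylation with 16 in THF/HMPA at −40 to 0 °C comes back to the route at 20.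

2. Step 13. The ionised ketal may lose the C3 proton faster than it adds water, so that ring A aromatises with the C4 methyl ether still in place. Prolonged acid may also protonate the chain alkenes or close the ortho-prenyl phenol to a chroman. The fallback makes loss of methanol the intended path. It sets out from 20: PPTS (cat.) in dry toluene at 40 °C would eliminate methanol and tautomerise the dienone to 2-(all-E-hexaprenyl)-4,6-dimethoxy-3-methylphenol F2. Oxidative demethylation of this para-methoxyphenol with (NH4)2Ce(NO3)6 in MeCN/H2O at 0 °C then gives the quinone directly and comes back to the route at 23.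

3. Step 4. Site selectivity among the three trisubstituted alkenes may be poor, and over-oxidation to the enal may lower the return of the E-allylic alcohol. The fallback builds the terminal E-allylic alcohol by chain degradation and olefination. It sets out from 6: NBS in THF/H2O at 0 °C would add HOBr selectively across the terminal alkene to give racemic (6E,10E)-3-bromo-12-(tert-butyldimethylsilyloxy)-2,6,10-trimethyldodeca-6,10-dien-2-ol F3. K2CO3 in MeOH closes it to racemic (2E,6E)-10,11-epoxyfarnesyl tert-butyldimethylsilyl ether F4. H5IO6 in THF/H2O at 0 °C cleaves the epoxide to (4E,8E)-10-(tert-butyldimethylsilyloxy)-4,8-dimethyldeca-4,8-dienal F5. Wittig olefination with the stabilised ylide Ph3P=C(CH3)CO2Et in CH2Cl2 gives ethyl (2E,6E,10E)-12-(tert-butyldimethylsilyloxy)-2,6,10-trimethyldodeca-2,6,10-trienoate F6. Reduction with i-Bu2AlH in toluene at −78 °C comes back to the route at 7.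

**Further compounds**

F1 | step 12 | racemic trimethyl[(4,4,6-trimethoxy-3-methylcyclohexa-1,5-dien-1-yl)oxy]silane | C[Si](C)(C)OC1=CC(C)C(OC)(OC)C=C1OC
F2 | step 13 | 2-(all-E-hexaprenyl)-4,6-dimethoxy-3-methylphenol | COc1cc(OC)c(C)c(C/C=C(\C)CC/C=C(\C)CC/C=C(\C)CC/C=C(\C)CC/C=C(\C)CCC=C(C)C)c1O
F3 | step 4 | racemic (6E,10E)-3-bromo-12-(tert-butyldimethylsilyloxy)-2,6,10-trimethyldodeca-6,10-dien-2-ol | CC(C)(C)[Si](C)(C)OC/C=C(\C)CC/C=C(\C)CCC(Br)C(C)(C)O
F4 | step 4 | racemic (2E,6E)-10,11-epoxyfarnesyl tert-butyldimethylsilyl ether | CC(C)(C)[Si](C)(C)OC/C=C(\C)CC/C=C(\C)CCC1OC1(C)C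
F5 | step 4 | (4E,8E)-10-(tert-butyldimethylsilyloxy)-4,8-dimethyldeca-4,8-dienal | CC(C)(C)[Si](C)(C)OC/C=C(\C)CC/C=C(\C)CCC=O
F6 | step 4 | ethyl (2E,6E,10E)-12-(tert-butyldimethylsilyloxy)-2,6,10-trimethyldodeca-2,6,10-trienoate | CC(C)(C)[Si](C)(C)OC/C=C(\C)CC/C=C(\C)CC/C=C(\C)C(=O)OCC
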